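**Assumption:** the target is taken as the drawn enol tautomer, i.e. the (1R,2R,4aR,6R,8aS)-decalin carrying an L-threonine-derived (5S, 1'R) tetramic acid. Decalin atoms are numbered as in naphthalene (C1 quaternary, C2 dienyl, C3=C4, C4a, C5–C8, C8a).

## Retrosynthetic overview

1. Tetramic acid last: Lacey–Dieckmann closure of the threonine β-ketoamide 18, from β-keto thioester 16, from decalin aldehyde 14 (ester 13).
2. C3=C4 and the trans ring-fusion hydrogen H-4a come from a palladium/formate 1,3-transposition of the inverted C3 formate 12; the dienyl comes from a Wittig reaction on the C2 aldehyde of 8.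
3. Rings B and A form in one operation: enol ether–enyne metathesis/ring-closing metathesis of 2 with 6 closes ring B and gives the 1-silyloxy diene 7; an endo Diels–Alder with the fumaraldehydic ester 5 in the same pot closes ring A.
4. The drawn isomer has H-2 trans to H-4a and an axial C6 methyl (cis to the C8a–C1 bond). The cycloaddition sets C1, C2 and C8a against C6; H-4a is set afterwards by palladium.
5. Ring order: B, then A (same pot), then the tetramic acid. C6 comes from (R)-citronellal.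

## Route

Step 1
Reactants: 1 (R)-citronellal
Product: 2 (4R)-4,8-dimethylnon-7-en-1-yne
Conditions: dimethyl (1-diazo-2-oxopropyl)phosphonate, K2CO3, MeOH, 0 °C to rt
Reagents that add atoms: dimethyl (1-diazo-2-oxopropyl)phosphonate, CC(=O)C(=[N+]=[N-])P(=O)(OC)OC
Why: Seyferth–Gilbert homologation (Ohira–Bestmann variant) turns the aldehyde into the terminal alkyne; the stereocentre (later C6) is β to the carbonyl and is not touched.

Step 2
Reactants: 3 glyoxal (40% in water, 5 equiv); 4 ethyl 2-(triphenyl-λ5-phosphanylidene)propanoate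
Product: 5 ethyl (2E)-2-methyl-4-oxobut-2-enoate
Conditions: CH2Cl2/H2O, rt
Reagents that add atoms: none
Why: Wittig mono-olefination with a stabilised ylide is E-selective, so CHO ends trans to CO2Et and cis to the methyl group, the geometry the cycloaddition needs.

Step 3
Reactants: 2 (4R)-4,8-dimethylnon-7-en-1-yne; 6 tert-butyl(ethenyloxy)dimethylsilane (3 equiv); 5 ethyl (2E)-2-methyl-4-oxobut-2-enoate (1.5 equiv)
Product: 8 ethyl (1R,2S,3R,6R,8aS)-3-[(tert-butyldimethylsilyl)oxy]-2-formyl-1,6-dimethyl-1,2,3,5,6,7,8,8a-octahydronaphthalene-1-carboxylate, via silyloxy diene 7 (not isolated)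
Conditions: 6, second-generation Grubbs catalyst RuCl2(=CHPh)(PCy3)(H2IMes) (5 mol%), PhMe, 70 °C; excess 6 and isobutene removed under vacuum; then 5, PhMe, 90 °C
Reagents that add atoms: none
Why: Proposed new method: the Fischer carbene Ru=CH–OSi formed from 6 adds to the terminal alkyne (enol ether–alkyne cross metathesis), the resulting vinyl carbene closes ring B on the prenyl alkene (ring-closing metathesis, isobutene lost) to give the E-1-silyloxy diene 7, and 7 then undergoes a thermal Diels–Alder reaction with 5 to close ring A; the nucleophilic terminus C8a bonds to the carbon β to CHO (C1), CHO sits endo (cis to C3–O and to C8), the E-dienophile places C1–CH3 cis to C2–CHO and CO2Et cis to H-8a, and chair-like (axial) attack on the half-chair with pseudo-equatorial C6–CH3 puts the C8a–C1 bond cis to that methyl; closest known reaction types are enol ether–alkyne metathesis, tandem enyne metathesis/Diels–Alder and the Alder endo rule for 1-oxy dienes.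

Step 4
Reactants: 8 ethyl (1R,2S,3R,6R,8aS)-3-[(tert-butyldimethylsilyl)oxy]-2-formyl-1,6-dimethyl-1,2,3,5,6,7,8,8a-octahydronaphthalene-1-carboxylate
Product: 10 ethyl (1R,2S,3R,6R,8aS)-3-[(tert-butyldimethylsilyl)oxy]-1,6-dimethyl-2-[(1E,3E)-penta-1,3-dien-1-yl]-1,2,3,5,6,7,8,8a-octahydronaphthalene-1-carboxylate, via Z-dienyl isomer 9 (not isolated)
Conditions: (E)-but-2-en-1-yl(triphenyl)phosphonium bromide, KN(SiMe3)2, THF, −78 to 0 °C; then I2 (5 mol%), hexane, daylight, rt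
Reagents that add atoms: (E)-but-2-en-1-yl(triphenyl)phosphonium bromide, C/C=C/C[P+](c1ccccc1)(c1ccccc1)c1ccccc1.[Br-]
Why: Wittig olefination with the semi-stabilised crotyl ylide gives an E/Z mixture at the new double bond, and iodine-catalysed equilibration converts it to the E,E-diene; addition at −78 °C outpaces enolisation, so C2 keeps its configuration.

Step 5
Reactants: 10 ethyl (1R,2S,3R,6R,8aS)-3-[(tert-butyldimethylsilyl)oxy]-1,6-dimethyl-2-[(1E,3E)-penta-1,3-dien-1-yl]-1,2,3,5,6,7,8,8a-octahydronaphthalene-1-carboxylate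
Product: 11 ethyl (1R,2S,3R,6R,8aS)-3-hydroxy-1,6-dimethyl-2-[(1E,3E)-penta-1,3-dien-1-yl]-1,2,3,5,6,7,8,8a-octahydronaphthalene-1-carboxylate
Conditions: Bu4NF, THF, 0 °C
Reagents that add atoms: none
Why: Fluoride-mediated cleavage of the silyl ether; the hindered ester and the alkenes are inert.

Step 6
Reactants: 11 ethyl (1R,2S,3R,6R,8aS)-3-hydroxy-1,6-dimethyl-2-[(1E,3E)-penta-1,3-dien-1-yl]-1,2,3,5,6,7,8,8a-octahydronaphthalene-1-carboxylate
Product: 12 ethyl (1R,2S,3S,6R,8aS)-3-(formyloxy)-1,6-dimethyl-2-[(1E,3E)-penta-1,3-dien-1-yl]-1,2,3,5,6,7,8,8a-octahydronaphthalene-1-carboxylate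
Conditions: HCO2H, PPh3, i-PrO2CN=NCO2i-Pr, THF, 0 °C to rt
Reagents that add atoms: formic acid, OC=O
Why: Mitsunobu esterification inverts C3 (3R to 3S), placing the formate on the face opposite to the one where H-4a is needed.

Step 7
Reactants: 12 ethyl (1R,2S,3S,6R,8aS)-3-(formyloxy)-1,6-dimethyl-2-[(1E,3E)-penta-1,3-dien-1-yl]-1,2,3,5,6,7,8,8a-octahydronaphthalene-1-carboxylate
Product: 13 ethyl (1R,2R,4aR,6R,8aS)-1,6-dimethyl-2-[(1E,3E)-penta-1,3-dien-1-yl]-1,2,4a,5,6,7,8,8a-octahydronaphthalene-1-carboxylate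
Conditions: Pd(OAc)2 (5 mol%), n-Bu3P (10 mol%), 1,4-dioxane, 80 °C
Reagents that add atoms: none
Why: Tsuji–Mandai hydrogenolysis of an allylic formate: zerovalent palladium ionises the formate with inversion, loss of CO2 gives Pd–H, and hydride is delivered on the palladium face to the more substituted allyl terminus C4a, which sets H-4a trans to H-8a and moves the alkene to C3=C4.

Step 8
Reactants: 13 ethyl (1R,2R,4aR,6R,8aS)-1,6-dimethyl-2-[(1E,3E)-penta-1,3-dien-1-yl]-1,2,4a,5,6,7,8,8a-octahydronaphthalene-1-carboxylate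
Product: 14 (1R,2R,4aR,6R,8aS)-1,6-dimethyl-2-[(1E,3E)-penta-1,3-dien-1-yl]-1,2,4a,5,6,7,8,8a-octahydronaphthalene-1-carbaldehyde
Conditions: i-Bu2AlH (1.2 equiv), CH2Cl2, −78 °C; aq. KNaC4H4O6 work-up
Reagents that add atoms: none
Why: Partial reduction of the ester; the aluminium hemiacetal on the quaternary carbon is stable at −78 °C and gives the aldehyde on work-up.

Step 9
Reactants: 14 (1R,2R,4aR,6R,8aS)-1,6-dimethyl-2-[(1E,3E)-penta-1,3-dien-1-yl]-1,2,4a,5,6,7,8,8a-octahydronaphthalene-1-carbaldehyde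
Product: 15 S-tert-butyl 3-[(1R,2R,4aR,6R,8aS)-1,6-dimethyl-2-[(1E,3E)-penta-1,3-dien-1-yl]-1,2,4a,5,6,7,8,8a-octahydronaphthalen-1-yl]-3-hydroxypropanethioate (both carbinol epimers)
Conditions: S-tert-butyl ethanethioate, LiN(i-Pr)2, THF, −78 °C; then 14
Reagents that add atoms: S-tert-butyl ethanethioate, CC(=O)SC(C)(C)C
Why: Aldol addition of the thioester lithium enolate to the non-enolisable aldehyde; the new carbinol centre is oxidised away in the next step.

Step 10
Reactants: 15 S-tert-butyl 3-[(1R,2R,4aR,6R,8aS)-1,6-dimethyl-2-[(1E,3E)-penta-1,3-dien-1-yl]-1,2,4a,5,6,7,8,8a-octahydronaphthalen-1-yl]-3-hydroxypropanethioate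
Product: 16 S-tert-butyl 3-[(1R,2R,4aR,6R,8aS)-1,6-dimethyl-2-[(1E,3E)-penta-1,3-dien-1-yl]-1,2,4a,5,6,7,8,8a-octahydronaphthalen-1-yl]-3-oxopropanethioate
Conditions: Dess–Martin periodinane, NaHCO3, CH2Cl2, 0 °C to rt
Reagents that add atoms: none
Why: Dess–Martin oxidation of the secondary alcohol to the β-keto thioester under near-neutral conditions that leave the diene alone.

Step 11
Reactants: 16 S-tert-butyl 3-[(1R,2R,4aR,6R,8aS)-1,6-dimethyl-2-[(1E,3E)-penta-1,3-dien-1-yl]-1,2,4a,5,6,7,8,8a-octahydronaphthalen-1-yl]-3-oxopropanethioate; 17 methyl L-threoninate hydrochloride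
Product: 18 methyl (2S,3R)-2-{3-[(1R,2R,4aR,6R,8aS)-1,6-dimethyl-2-[(1E,3E)-penta-1,3-dien-1-yl]-1,2,4a,5,6,7,8,8a-octahydronaphthalen-1-yl]-3-oxopropanamido}-3-hydroxybutanoate
Conditions: AgOCOCF3 (2.2 equiv), Et3N (3 equiv), THF, 0 °C to rt
Reagents that add atoms: none
Why: Silver-promoted aminolysis of the thioester is N-selective (the free hydroxyl does not compete) and leaves both threonine stereocentres untouched.

Step 12
Reactants: 18 methyl (2S,3R)-2-{3-[(1R,2R,4aR,6R,8aS)-1,6-dimethyl-2-[(1E,3E)-penta-1,3-dien-1-yl]-1,2,4a,5,6,7,8,8a-octahydronaphthalen-1-yl]-3-oxopropanamido}-3-hydroxybutanoate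
Product: 19 (5S)-3-{[(1R,2R,4aR,6R,8aS)-1,6-dimethyl-2-[(1E,3E)-penta-1,3-dien-1-yl]-1,2,4a,5,6,7,8,8a-octahydronaphthalen-1-yl]carbonyl}-4-hydroxy-5-[(1R)-1-hydroxyethyl]-1,5-dihydro-2H-pyrrol-2-one (target)
Conditions: KOt-Bu, t-BuOH/THF, rt, 15 min; then aq. HCl to pH 3
Reagents that add atoms: none
Why: Lacey–Dieckmann cyclisation of the doubly stabilised carbanion onto the methyl ester closes the tetramic acid; a short reaction time keeps C5 (S) from epimerising, and the side-chain alkoxide has no productive pathway.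

## Compound list

1 | (R)-citronellal, (3R)-3,7-dimethyloct-6-enal | O=CC[C@H](C)CCC=C(C)C | starting material
2 | (4R)-4,8-dimethylnon-7-en-1-yne | C#CC[C@H](C)CCC=C(C)C | intermediate
3 | glyoxal (ethanedial) | O=CC=O | starting material
4 | ethyl 2-(triphenyl-λ5-phosphanylidene)propanoate | CCOC(=O)C(C)=P(c1ccccc1)(c1ccccc1)c1ccccc1 | starting material
5 | ethyl (2E)-2-methyl-4-oxobut-2-enoate | CCOC(=O)/C(C)=C/C=O | intermediate
6 | tert-butyl(ethenyloxy)dimethylsilane | C=CO[Si](C)(C)C(C)(C)C | starting material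
7 | tert-butyl(dimethyl)({(E)-2-[(5R)-5-methylcyclohex-1-en-1-yl]ethenyl}oxy)silane | CC(C)(C)[Si](C)(C)O/C=C/C1=CCC[C@@H](C)C1 | intermediate
8 | ethyl (1R,2S,3R,6R,8aS)-3-[(tert-butyldimethylsilyl)oxy]-2-formyl-1,6-dimethyl-1,2,3,5,6,7,8,8a-octahydronaphthalene-1-carboxylate | O=C[C@@H]1[C@H](O[Si](C)(C)C(C)(C)C)C=C2C[C@H](C)CC[C@@H]2[C@@]1(C)C(=O)OCC | intermediate
9 | ethyl (1R,2S,3R,6R,8aS)-3-[(tert-butyldimethylsilyl)oxy]-1,6-dimethyl-2-[(1Z,3E)-penta-1,3-dien-1-yl]-1,2,3,5,6,7,8,8a-octahydronaphthalene-1-carboxylate | C/C=C/C=C\[C@@H]1[C@H](O[Si](C)(C)C(C)(C)C)C=C2C[C@H](C)CC[C@@H]2[C@@]1(C)C(=O)OCC | intermediate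
10 | ethyl (1R,2S,3R,6R,8aS)-3-[(tert-butyldimethylsilyl)oxy]-1,6-dimethyl-2-[(1E,3E)-penta-1,3-dien-1-yl]-1,2,3,5,6,7,8,8a-octahydronaphthalene-1-carboxylate | C/C=C/C=C/[C@@H]1[C@H](O[Si](C)(C)C(C)(C)C)C=C2C[C@H](C)CC[C@@H]2[C@@]1(C)C(=O)OCC | intermediate
11 | ethyl (1R,2S,3R,6R,8aS)-3-hydroxy-1,6-dimethyl-2-[(1E,3E)-penta-1,3-dien-1-yl]-1,2,3,5,6,7,8,8a-octahydronaphthalene-1-carboxylate | C/C=C/C=C/[C@@H]1[C@H](O)C=C2C[C@H](C)CC[C@@H]2[C@@]1(C)C(=O)OCC | intermediate
12 | ethyl (1R,2S,3S,6R,8aS)-3-(formyloxy)-1,6-dimethyl-2-[(1E,3E)-penta-1,3-dien-1-yl]-1,2,3,5,6,7,8,8a-octahydronaphthalene-1-carboxylate | C/C=C/C=C/[C@@H]1[C@@H](OC=O)C=C2C[C@H](C)CC[C@@H]2[C@@]1(C)C(=O)OCC | intermediate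
13 | ethyl (1R,2R,4aR,6R,8aS)-1,6-dimethyl-2-[(1E,3E)-penta-1,3-dien-1-yl]-1,2,4a,5,6,7,8,8a-octahydronaphthalene-1-carboxylate | C/C=C/C=C/[C@@H]1C=C[C@H]2C[C@H](C)CC[C@@H]2[C@@]1(C)C(=O)OCC | intermediate
14 | (1R,2R,4aR,6R,8aS)-1,6-dimethyl-2-[(1E,3E)-penta-1,3-dien-1-yl]-1,2,4a,5,6,7,8,8a-octahydronaphthalene-1-carbaldehyde | C/C=C/C=C/[C@@H]1C=C[C@H]2C[C@H](C)CC[C@@H]2[C@@]1(C)C=O | intermediate
15 | S-tert-butyl 3-[(1R,2R,4aR,6R,8aS)-1,6-dimethyl-2-[(1E,3E)-penta-1,3-dien-1-yl]-1,2,4a,5,6,7,8,8a-octahydronaphthalen-1-yl]-3-hydroxypropanethioate (both carbinol epimers) | C/C=C/C=C/[C@@H]1C=C[C@H]2C[C@H](C)CC[C@@H]2[C@@]1(C)C(O)CC(=O)SC(C)(C)C | intermediate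
16 | S-tert-butyl 3-[(1R,2R,4aR,6R,8aS)-1,6-dimethyl-2-[(1E,3E)-penta-1,3-dien-1-yl]-1,2,4a,5,6,7,8,8a-octahydronaphthalen-1-yl]-3-oxopropanethioate | C/C=C/C=C/[C@@H]1C=C[C@H]2C[C@H](C)CC[C@@H]2[C@@]1(C)C(=O)CC(=O)SC(C)(C)C | intermediate
17 | methyl L-threoninate hydrochloride | C[C@@H](O)[C@H](N)C(=O)OC.Cl | starting material
18 | methyl (2S,3R)-2-{3-[(1R,2R,4aR,6R,8aS)-1,6-dimethyl-2-[(1E,3E)-penta-1,3-dien-1-yl]-1,2,4a,5,6,7,8,8a-octahydronaphthalen-1-yl]-3-oxopropanamido}-3-hydroxybutanoate | C/C=C/C=C/[C@@H]1C=C[C@H]2C[C@H](C)CC[C@@H]2[C@@]1(C)C(=O)CC(=O)N[C@@H]([C@@H](C)O)C(=O)OC | intermediate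
19 | (5S)-3-{[(1R,2R,4aR,6R,8aS)-1,6-dimethyl-2-[(1E,3E)-penta-1,3-dien-1-yl]-1,2,4a,5,6,7,8,8a-octahydronaphthalen-1-yl]carbonyl}-4-hydroxy-5-[(1R)-1-hydroxyethyl]-1,5-dihydro-2H-pyrrol-2-one | C/C=C/C=C/[C@@H]1C=C[C@H]2C[C@H](C)CC[C@@H]2[C@@]1(C)C(=O)C1=C(O)[C@H]([C@@H](C)O)NC1=O | target

## Step count and risks

Total step count: 12. Longest linear sequence: 11 (steps 1 and 3 to 12; step 2 is the side branch to 5).

**Step 3 (one-pot metathesis cascade and cycloaddition).** The Fischer carbene may turn over poorly, the enol ether may form largely as the unreactive Z isomer, and the cycloaddition must bond C8a to the more hindered carbon of 5. Fallback: build the diene stepwise and run the cycloaddition separately. Setting out from 2, chemoselective ozonolysis of the trisubstituted alkene (O3, CH2Cl2, −78 °C; Me2S) gives (4R)-4-methylhept-6-ynal F1. Wittig methylenation gives (4R)-4-methyloct-7-en-1-yne F2. Ordinary ring-closing enyne metathesis (second-generation Grubbs catalyst, ethylene atmosphere) gives (5R)-1-ethenyl-5-methylcyclohex-1-ene F3. Hydroboration of the terminal alkene with 9-BBN and NaOH/H2O2 gives 2-[(5R)-5-methylcyclohex-1-en-1-yl]ethan-1-ol F4. Dess–Martin oxidation gives [(5R)-5-methylcyclohex-1-en-1-yl]acetaldehyde F5. Silylation (TBSOTf, Et3N) gives the dienol ether 7, now isolated and enriched in the E isomer, and heating it with 5 returns the route at 8.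

**Step 4 (Wittig reaction on an α-branched, β-silyloxy aldehyde).** Enolisation, β-elimination or incomplete E,E-equilibration are possible. Fallback: setting out from 8, Takai iodo-olefination (CrCl2, CHI3, THF; non-basic) gives ethyl (1R,2S,3R,6R,8aS)-3-[(tert-butyldimethylsilyl)oxy]-2-[(E)-2-iodoethenyl]-1,6-dimethyl-1,2,3,5,6,7,8,8a-octahydronaphthalene-1-carboxylate F6. Suzuki coupling with (E)-prop-1-en-1-ylboronic acid (Pd(PPh3)4, K3PO4, THF/H2O) returns the route at 10.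

**Step 7 (palladium/formate transposition).** Hydride delivery might go to C3, or β-hydride elimination might give a diene. Fallback: reductive transposition through a tosylhydrazone instead of a π-allyl complex. Setting out from 11, Dess–Martin oxidation gives the enone ethyl (1R,2S,6R,8aS)-1,6-dimethyl-3-oxo-2-[(1E,3E)-penta-1,3-dien-1-yl]-1,2,3,5,6,7,8,8a-octahydronaphthalene-1-carboxylate F7. Condensation with p-toluenesulfonylhydrazide gives its tosylhydrazone F8. Catecholborane followed by NaOAc·3H2O adds hydride to C3 from the face away from the 1,3-related C1 methyl group, and the resulting diazene passes its hydrogen to C4a on the lower face with loss of N2. This returns the route at 13, with 12 bypassed.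

Further compounds
F1 | step 3 | (4R)-4-methylhept-6-ynal | C#CC[C@H](C)CCC=O
F2 | step 3 | (4R)-4-methyloct-7-en-1-yne | C#CC[C@H](C)CCC=C
F3 | step 3 | (5R)-1-ethenyl-5-methylcyclohex-1-ene | C=CC1=CCC[C@@H](C)C1
F4 | step 3 | 2-[(5R)-5-methylcyclohex-1-en-1-yl]ethan-1-ol | OCCC1=CCC[C@@H](C)C1
F5 | step 3 | [(5R)-5-methylcyclohex-1-en-1-yl]acetaldehyde | O=CCC1=CCC[C@@H](C)C1
F6 | step 4 | ethyl (1R,2S,3R,6R,8aS)-3-[(tert-butyldimethylsilyl)oxy]-2-[(E)-2-iodoethenyl]-1,6-dimethyl-1,2,3,5,6,7,8,8a-octahydronaphthalene-1-carboxylate | I/C=C/[C@@H]1[C@H](O[Si](C)(C)C(C)(C)C)C=C2C[C@H](C)CC[C@@H]2[C@@]1(C)C(=O)OCC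
F7 | step 7 | ethyl (1R,2S,6R,8aS)-1,6-dimethyl-3-oxo-2-[(1E,3E)-penta-1,3-dien-1-yl]-1,2,3,5,6,7,8,8a-octahydronaphthalene-1-carboxylate | C/C=C/C=C/[C@@H]1C(=O)C=C2C[C@H](C)CC[C@@H]2[C@@]1(C)C(=O)OCC
F8 | step 7 | p-toluenesulfonylhydrazone of F7 | C/C=C/C=C/[C@@H]1C(=NNS(=O)(=O)c3ccc(C)cc3)C=C2C[C@H](C)CC[C@@H]2[C@@]1(C)C(=O)OCC
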